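TBS = tert-butyldimethylsilyl, PMB = 4-methoxybenzyl. Core lettering used throughout: bridge carbons a (quaternary, CH3 and CH2O-angelate), k (CHOAc), j (CH2), i (CHO-senecioate); cyclobutane carbons b (CH bonded to a), h (C–CH3 bonded to i), c and g (the two remaining CH); enone bridge d (C=O, on c), e (=CH), f (=C–CH3, on g).

**Plan**
- Retrosynthesis: remove the three esters, open the enone ring at e=f (intramolecular Horner–Wadsworth–Emmons), then cut a–b and h–i together. The cyclobutane diagonal b···h becomes the central bond of acyl bicyclo[1.1.0]butane 15, the bridge a–k–j–i becomes silyl dienol ether 20, and the methyl on h is the reduced activating carbonyl.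
- Forward: a rhodium carbene builds the bicyclobutane; the key annulation opens its central bond and closes the seven-membered ring (bicyclo[4.1.1]octene); the cyclohexenone ring closes late, before the ester installations.
- Enabling feature: b and h are 1,3-related on the cyclobutane and carry the four-carbon bridge on one face, while the enone bridge d–e–f sits on c and g on the other face. Hence c and g can be exo-substituted wings of a bicyclobutane whose concave face stays open to the diene.
- Stereochemistry: (S)-lactate, Felkin addition and Claisen chirality transfer fix c; the cyclopropanation fixes b and g. The key step fixes a, b, h and i (concave-face entry, ring-locked diene geometry, bisoxazoline ligand for the side of approach). Carbinol k comes from a hydroxyl-directed reduction.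

Key step: step 12

Assumption 1: silyl ether 4 and ynone 16 are purchased (16 is otherwise one MnO2 oxidation from pent-1-yn-3-ol).
Assumption 2: for the chiral catalyst Rh2(R-NTTL)4 in step 6 the enantiomer written is a working choice; the sense of induction on this new substrate is not claimed, and the antipode is used if it proves the matched one. For the bisoxazoline in step 12, whichever enantiomer gives the drawn adduct is meant.

Step 1
Reactants: 1 ethyl (S)-lactate
Product: 2 ethyl (2S)-2-[(tert-butyldimethylsilyl)oxy]propanoate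
Conditions: TBSCl, imidazole, DMF, 0 °C to rt
Reagents that add atoms: tert-butyldimethylsilyl chloride, CC(C)(C)[Si](C)(C)Cl
Why: Imidazole-promoted silyl ether formation leaves the stereocentre untouched and installs the non-chelating group that steers the later Felkin addition.

Step 2
Reactants: 2 ethyl (2S)-2-[(tert-butyldimethylsilyl)oxy]propanoate
Product: 3 (2S)-2-[(tert-butyldimethylsilyl)oxy]propanal
Conditions: i-Bu2AlH (1.05 equiv), CH2Cl2, −78 °C; Rochelle-salt work-up
Reagents that add atoms: none
Why: Partial ester reduction with i-Bu2AlH stops at the aldehyde because the tetrahedral aluminate survives at −78 °C; the aldehyde is used at once to avoid racemisation.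

Step 3
Reactants: 4 tert-butyldimethyl(prop-2-yn-1-yloxy)silane; 3 (2S)-2-[(tert-butyldimethylsilyl)oxy]propanal
Product: 7 (2S,3R,4E)-2,6-bis[(tert-butyldimethylsilyl)oxy]hex-4-en-3-ol, via alkenylzirconocene chloride 5 (not isolated), via alkenyl(methyl)zinc 6 (not isolated)
Conditions: Cp2Zr(H)Cl, CH2Cl2, rt; Me2Zn, −65 °C; then 3, 0 °C
Reagents that add atoms: Cp2Zr(H)Cl, [H][Zr](Cl)(C1C=CC=C1)C1C=CC=C1 (zirconium stays in 5 only); Me2Zn, C[Zn]C (zinc stays in 6 only)
Why: syn-Hydrozirconation gives the E-alkenyl metal, zirconium-to-zinc transmetalation makes it add to the aldehyde, and Felkin–Anh addition (silyloxy group anti to the nucleophile, no chelation) should set the 3R carbinol anti to the 2S ether; the minor syn epimer is removed here because it would later surface as the enantiomeric series.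

Step 4
Reactants: 7 (2S,3R,4E)-2,6-bis[(tert-butyldimethylsilyl)oxy]hex-4-en-3-ol; 8 trimethyl orthoacetate
Product: 10 methyl (3S,4E,6S)-6-[(tert-butyldimethylsilyl)oxy]-3-{[(tert-butyldimethylsilyl)oxy]methyl}hept-4-enoate, via mixed ketene acetal 9 (not isolated)
Conditions: MeC(OMe)3 (excess), EtCO2H (cat.), xylene, 135 °C, MeOH distilled off
Reagents that add atoms: none
Why: Johnson–Claisen rearrangement through a chair with the silyloxyethyl group equatorial transfers the carbinol chirality suprafacially to the new C–C bond, giving the 3S centre (future c) and the E-alkene.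

Step 5
Reactants: 10 methyl (3S,4E,6S)-6-[(tert-butyldimethylsilyl)oxy]-3-{[(tert-butyldimethylsilyl)oxy]methyl}hept-4-enoate
Product: 12 methyl (3R,4E,6S)-2-diazo-6-[(tert-butyldimethylsilyl)oxy]-3-{[(tert-butyldimethylsilyl)oxy]methyl}hept-4-enoate, via trifluoroacetyl ester 11 (not isolated)
Conditions: LiN(SiMe3)2, THF, −78 °C; CF3CO2CH2CF3; then MsN3, Et3N, MeCN, rt
Reagents that add atoms: 2,2,2-trifluoroethyl trifluoroacetate, O=C(OCC(F)(F)F)C(F)(F)F (acyl group stays in 11 only); methanesulfonyl azide, CS(=O)(=O)N=[N+]=[N-]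
Why: Regitz-type detrifluoroacetylative diazo transfer: Claisen acylation activates the α-carbon and the sulfonyl azide then delivers N2 with loss of the trifluoroacetyl group, while the non-enolisable C3 keeps its configuration (its descriptor changes only by priority).

Step 6
Reactants: 12 methyl (3R,4E,6S)-2-diazo-6-[(tert-butyldimethylsilyl)oxy]-3-{[(tert-butyldimethylsilyl)oxy]methyl}hept-4-enoate
Product: 13 methyl (2R,4S)-2-{[(tert-butyldimethylsilyl)oxy]methyl}-4-{(1S)-1-[(tert-butyldimethylsilyl)oxy]ethyl}bicyclo[1.1.0]butane-1-carboxylate (both side chains exo)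
Conditions: dirhodium tetrakis[N-(1,8-naphthaloyl)-(R)-tert-leucinate], Rh2(R-NTTL)4 (1 mol %), toluene, −78 °C
Reagents that add atoms: none
Why: Intramolecular cyclopropanation of the rhodium carbene of a 2-diazopent-4-enoate (bicyclobutanation), with a bulky carboxylate catalyst at low temperature to hold back 1,2-hydride migration; the E-alkene places the silyloxyethyl group exo on g, and allylic strain (C3–H eclipsing the alkene) places the silyloxymethyl group exo on c, so the C3 centre dictates b and g.

Step 7
Reactants: 13 bicyclobutane methyl ester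
Product: 14 (2R,4S)-2-{[(tert-butyldimethylsilyl)oxy]methyl}-4-{(1S)-1-[(tert-butyldimethylsilyl)oxy]ethyl}bicyclo[1.1.0]butane-1-carboxylic acid
Conditions: LiOH, THF/MeOH/H2O, 0 °C to rt; NaH2PO4 buffer (pH 5), used without storage
Reagents that add atoms: lithium hydroxide, [Li+].[OH-]
Why: Saponification of the bridgehead ester is compatible with the base-stable bicyclobutane, and the buffered acidification protects the acid-labile central bond.

Step 8
Reactants: 14 bicyclobutane carboxylic acid
Product: 15 (3,5-dimethyl-1H-pyrazol-1-yl){(2R,4S)-2-{[(tert-butyldimethylsilyl)oxy]methyl}-4-{(1S)-1-[(tert-butyldimethylsilyl)oxy]ethyl}bicyclo[1.1.0]butan-1-yl}methanone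
Conditions: 3,5-dimethylpyrazole, DCC, DMAP (cat.), CH2Cl2, 0 °C to rt
Reagents that add atoms: 3,5-dimethyl-1H-pyrazole, Cc1cc(C)[nH]n1
Why: Carbodiimide coupling gives the N-acylpyrazole, a two-point-binding activating group (carbonyl O and N2) that allows a mild chelating chiral Lewis acid in the key step and is easily reduced afterwards.

Step 9
Reactants: 16 pent-1-yn-3-one; 17 4-methoxybenzyl alcohol
Product: 18 (1E)-1-[(4-methoxybenzyl)oxy]pent-1-en-3-one
Conditions: DABCO (10 mol %), CH2Cl2, 0 °C to rt
Reagents that add atoms: none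
Why: Amine-catalysed oxa-Michael addition of an alcohol to a terminal ynone gives the thermodynamically preferred E β-alkoxy enone.

Step 10
Reactants: 18 (1E)-1-[(4-methoxybenzyl)oxy]pent-1-en-3-one
Product: 19 (1E)-5-hydroxy-1-[(4-methoxybenzyl)oxy]-4-methylpent-1-en-3-one (racemic at C4)
Conditions: LiN(SiMe3)2, THF, −78 °C; monomeric CH2O in THF (cracked paraformaldehyde), −78 °C; NH4Cl
Reagents that add atoms: formaldehyde, C=O
Why: Kinetic α′-deprotonation of the vinylogous ester gives the cross-conjugated enolate, which undergoes aldol addition to formaldehyde; the new centre is racemic and becomes planar in the next step.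

Step 11
Reactants: 19 (1E)-5-hydroxy-1-[(4-methoxybenzyl)oxy]-4-methylpent-1-en-3-one
Product: 20 2,2-di-tert-butyl-6-{(E)-2-[(4-methoxybenzyl)oxy]ethenyl}-5-methyl-4H-1,3,2-dioxasiline
Conditions: t-Bu2Si(OTf)2, Et3N, CH2Cl2, −78 to 0 °C
Reagents that add atoms: di-tert-butylsilyl bis(trifluoromethanesulfonate), CC(C)(C)[Si](OS(=O)(=O)C(F)(F)F)(OS(=O)(=O)C(F)(F)F)C(C)(C)C
Why: Silylation of the primary alcohol followed by intramolecular soft enolisation (silyl triflate and amine) closes the six-membered dioxasiline, which can form only with CH2O and the enol oxygen cis, so the Z geometry at a=k is fixed; a is the only enolisable position.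

Step 12
Reactants: 15 bicyclobutane N-acylpyrazole; 20 dioxasiline dienol ether
Product: 21 bicyclo[4.1.1]octene with the pyrazolylcarbonyl group on h, the silylene enol ether (k=j) tied to the CH2O on a, the PMB ether on i and the TBS-protected arms on c and g
Conditions: Cu(OTf)2 (10 mol %), 2,2′-isopropylidenebis(4-tert-butyl-2-oxazoline) (11 mol %; the enantiomer that delivers 21), 4 Å molecular sieves, CH2Cl2, −40 to 0 °C
Reagents that add atoms: none
Why: Proposed new method: the copper-chelated N-acylpyrazole polarises the central b–h bond, the fully substituted enol-ether carbon a attacks b on the concave face with inversion (strain-release homo-Michael addition), and the copper enolate at h then adds to the ether-stabilised oxocarbenium carbon i in the same encounter, leaving the cyclic silyl enol ether at j=k; the closest known reaction type is the Lewis-acid-catalysed formal [4π+2σ] annulation of acyl bicyclobutanes with silyl dienol ethers to bicyclo[4.1.1]octenes, known only for less substituted partners. The seven-membered ring closes by a 7-(enolexo)-exo-trig aldol-type attack of the h enolate on i across the 1,3-positions of the released cyclobutane, so both new bonds are cis and the exo arms on c and g finish on the opposite face. Centres b and h follow from this concave-face entry (inversion at b, cis closure at h), while a and i are fixed relative to each other by the diene geometry (Z at a=k locked by the dioxasiline ring, E at j=i) and suprafacial addition, which places the CH2O on a and the OPMB on i cis. Their sense relative to the unlike arms on c and g has no control element in the substrate, because the arms point away from the reacting face, and is assigned to the C2-symmetric bisoxazoline on divalent copper, which is expected to shield one of the two concave-face quadrants next to h for either rotamer of the acyl group. Regiochemistry (a to b, h to i) follows from polarity, and closure at i rather than at k is expected because the charge is held at i by the ether oxygen and k is flanked by the new quaternary carbon.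

Step 13
Reactants: 21 annulation product
Product: 22 primary alcohol (CH2OH on h)
Conditions: LiBH4, THF, 0 °C to rt
Reagents that add atoms: none
Why: N-Acylpyrazoles are active amides that borohydride reduces to the primary alcohol with loss of the pyrazole, while silyl ethers, the silyl enol ether and the PMB ether are inert.

Step 14
Reactants: 22 primary alcohol
Product: 23 mesylate (CH2OMs on h)
Conditions: MsCl, Et3N, CH2Cl2, 0 °C
Reagents that add atoms: methanesulfonyl chloride, CS(=O)(=O)Cl
Why: Sulfonylation via sulfene is insensitive to the neopentyl-type hindrance of the alcohol and touches no stereocentre.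

Step 15
Reactants: 23 mesylate
Product: 24 methyl compound (CH3 on h)
Conditions: LiEt3BH (excess), THF, 0 to 65 °C
Reagents that add atoms: none
Why: Hydride displacement of a primary sulfonate by LiEt3BH, the usual reagent for neopentyl-type sulfonates, converts the activating carbon into the methyl group on h by a polar path that avoids the cyclobutylcarbinyl radical.

Step 16
Reactants: 24 methyl compound
Product: 25 keto triol (ketone at k; CH2OH on a and on c; CH(OH)CH3 on g; PMB ether on i)
Conditions: HF·pyridine, pyridine/THF, 0 °C to rt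
Reagents that add atoms: none
Why: Fluoride removes both TBS ethers and the silylene, protodesilylation of the enol ether gives the ketone at k, and the acidic medium avoids retro-aldol loss of formaldehyde from the α-quaternary β-hydroxy ketone; the PMB ether is stable.

Step 17
Reactants: 25 keto triol
Product: 26 tetraol (k–OH trans to the CH2OH on a)
Conditions: Me4NBH(OAc)3, MeCN/AcOH, −30 °C
Reagents that add atoms: none
Why: Saksena–Evans hydroxyl-directed reduction: the CH2OH on a, the only hydroxyl β to the ketone, binds boron and delivers hydride to the carbonyl face on its own side, so the new k–OH should end trans to CH2OH and cis to the methyl on a, as in the target.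

Step 18
Reactants: 26 tetraol
Product: 27 acetonide (isopropylidene across a–CH2O and k–O; arm alcohols free)
Conditions: 2,2-dimethoxypropane, PPTS (cat.), CH2Cl2, 0 °C to rt
Reagents that add atoms: 2,2-dimethoxypropane, COC(C)(C)OC
Why: Acetal exchange is selective for the 1,3-diol (six-membered dioxane), since the two arm alcohols are 1,5-related and cannot form a cyclic acetal.

Step 19
Reactants: 27 acetonide diol
Product: 28 keto aldehyde (CHO on c, acetyl on g)
Conditions: Dess–Martin periodinane, NaHCO3, CH2Cl2, rt; used directly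
Reagents that add atoms: none
Why: Buffered Dess–Martin oxidation converts the primary and secondary arm alcohols to aldehyde and methyl ketone without base strong enough to epimerise the axial formyl group on c.

Step 20
Reactants: 28 keto aldehyde
Product: 29 β-ketophosphonate (C(=O)CH2P(O)(OMe)2 on c, acetyl on g)
Conditions: dimethyl (diazomethyl)phosphonate, SnCl2 (20 mol %), CH2Cl2, rt
Reagents that add atoms: dimethyl (diazomethyl)phosphonate, COP(=O)(OC)C=[N+]=[N-]
Why: Roskamp homologation: SnCl2-catalysed addition of the diazophosphonate to the aldehyde and 1,2-hydride shift with loss of N2 gives the β-ketophosphonate, and the reaction is selective for the aldehyde over the methyl ketone.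

Step 21
Reactants: 29 β-ketophosphonate
Product: 30 tricyclic enone (c–C(=O)–CH=C(CH3)–g ring closed)
Conditions: K2CO3, 18-crown-6, toluene, 80 °C
Reagents that add atoms: none
Why: Intramolecular Horner–Wadsworth–Emmons olefination onto the methyl ketone closes the six-membered enone ring across the two cis, diaxial arms on c and g (a verbenone-type bicyclo[3.1.1]heptenone), and no new stereocentre arises.

Step 22
Reactants: 30 tricyclic enone acetonide
Product: 31 diol (CH2OH on a, OH on k)
Conditions: AcOH/THF/H2O, 40 °C
Reagents that add atoms: none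
Why: Mild acidic acetal hydrolysis frees the 1,3-diol without affecting the enone or the PMB ether.

Step 23
Reactants: 31 diol
Product: 32 mono-angelate (angelate on the CH2O of a, free OH on k)
Conditions: angelic acid, 2,4,6-trichlorobenzoyl chloride, Et3N, toluene, rt; then 31, 80 °C
Reagents that add atoms: angelic acid, C/C=C(/C)C(=O)O
Why: Yamaguchi-type mixed-anhydride esterification transfers the angeloyl group without Z-to-E isomerisation, and the primary alcohol should react ahead of the hindered secondary one.

Step 24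
Reactants: 32 mono-angelate
Product: 33 angelate acetate (OAc on k)
Conditions: Ac2O, DMAP (cat.), pyridine, rt
Reagents that add atoms: acetic anhydride, CC(=O)OC(C)=O
Why: DMAP-catalysed acylation acetylates the remaining secondary alcohol with retention at k.

Step 25
Reactants: 33 angelate acetate
Product: 34 alcohol (free OH on i)
Conditions: DDQ, CH2Cl2/pH 7 buffer, 0 °C
Reagents that add atoms: none
Why: Oxidative cleavage of the PMB ether by DDQ leaves the enone and both esters, including the angelate, intact.

Step 26
Reactants: 34 alcohol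
Product: 35 target compound CNP0179010.1
Conditions: 3-methylbut-2-enoyl chloride, pyridine, DMAP (cat.), CH2Cl2, 0 °C to rt
Reagents that add atoms: 3-methylbut-2-enoyl chloride, CC(C)=CC(=O)Cl
Why: Acylation of the secondary alcohol on i with the acid chloride under a weak base (to limit ketene formation and deconjugation) installs the senecioate with retention.

**Compound list**
1 | ethyl (S)-lactate | C[C@H](O)C(=O)OCC | starting material
2 | ethyl (2S)-2-[(tert-butyldimethylsilyl)oxy]propanoate | C[C@H](O[Si](C)(C)C(C)(C)C)C(=O)OCC | intermediate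
3 | (2S)-2-[(tert-butyldimethylsilyl)oxy]propanal | C[C@H](O[Si](C)(C)C(C)(C)C)C=O | intermediate
4 | tert-butyldimethyl(prop-2-yn-1-yloxy)silane | C#CCO[Si](C)(C)C(C)(C)C | starting material
5 | chloro{(E)-3-[(tert-butyldimethylsilyl)oxy]prop-1-enyl}zirconocene | CC(C)(C)[Si](C)(C)OC/C=C/[Zr](Cl)(C1C=CC=C1)C1C=CC=C1 | intermediate (not isolated)
6 | {(E)-3-[(tert-butyldimethylsilyl)oxy]prop-1-enyl}(methyl)zinc | CC(C)(C)[Si](C)(C)OC/C=C/[Zn]C | intermediate (not isolated)
7 | (2S,3R,4E)-2,6-bis[(tert-butyldimethylsilyl)oxy]hex-4-en-3-ol | C[C@H](O[Si](C)(C)C(C)(C)C)[C@H](O)/C=C/CO[Si](C)(C)C(C)(C)C | intermediate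
8 | trimethyl orthoacetate | COC(C)(OC)OC | starting material
9 | mixed ketene acetal of 7 (O-allyl O-methyl) | C=C(OC)O[C@H](/C=C/CO[Si](C)(C)C(C)(C)C)[C@H](C)O[Si](C)(C)C(C)(C)C | intermediate (not isolated)
10 | methyl (3S,4E,6S)-6-[(tert-butyldimethylsilyl)oxy]-3-{[(tert-butyldimethylsilyl)oxy]methyl}hept-4-enoate | COC(=O)C[C@H](CO[Si](C)(C)C(C)(C)C)/C=C/[C@H](C)O[Si](C)(C)C(C)(C)C | intermediate
11 | 2-(trifluoroacetyl) derivative of 10 (C2 epimers or enol) | COC(=O)C(C(=O)C(F)(F)F)[C@H](CO[Si](C)(C)C(C)(C)C)/C=C/[C@H](C)O[Si](C)(C)C(C)(C)C | intermediate (not isolated)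
12 | methyl (3R,4E,6S)-2-diazo-6-[(tert-butyldimethylsilyl)oxy]-3-{[(tert-butyldimethylsilyl)oxy]methyl}hept-4-enoate | COC(=O)C(=[N+]=[N-])[C@H](CO[Si](C)(C)C(C)(C)C)/C=C/[C@H](C)O[Si](C)(C)C(C)(C)C | intermediate
13 | methyl (2R,4S)-2-{[(tert-butyldimethylsilyl)oxy]methyl}-4-{(1S)-1-[(tert-butyldimethylsilyl)oxy]ethyl}bicyclo[1.1.0]butane-1-carboxylate, exo,exo | COC(=O)[C@]12[C@H](CO[Si](C)(C)C(C)(C)C)[C@H]1[C@@H]2[C@H](C)O[Si](C)(C)C(C)(C)C | intermediate
14 | the corresponding bicyclo[1.1.0]butane-1-carboxylic acid | OC(=O)[C@]12[C@H](CO[Si](C)(C)C(C)(C)C)[C@H]1[C@@H]2[C@H](C)O[Si](C)(C)C(C)(C)C | intermediate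
15 | the corresponding N-acyl-3,5-dimethylpyrazole (key-step precursor) | Cc1cc(C)n(n1)C(=O)[C@]12[C@H](CO[Si](C)(C)C(C)(C)C)[C@H]1[C@@H]2[C@H](C)O[Si](C)(C)C(C)(C)C | intermediate
16 | pent-1-yn-3-one | CCC(=O)C#C | starting material
17 | 4-methoxybenzyl alcohol | COc1ccc(CO)cc1 | starting material
18 | (1E)-1-[(4-methoxybenzyl)oxy]pent-1-en-3-one | CCC(=O)/C=C/OCc1ccc(OC)cc1 | intermediate
19 | (1E)-5-hydroxy-1-[(4-methoxybenzyl)oxy]-4-methylpent-1-en-3-one, racemic | CC(CO)C(=O)/C=C/OCc1ccc(OC)cc1 | intermediate
20 | 2,2-di-tert-butyl-6-{(E)-2-[(4-methoxybenzyl)oxy]ethenyl}-5-methyl-4H-1,3,2-dioxasiline (key-step precursor) | CC1=C(/C=C/OCc2ccc(OC)cc2)O[Si](C(C)(C)C)(C(C)(C)C)OC1 | intermediate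
21 | bicyclo[4.1.1]octene annulation product (acylpyrazole on h, silylene enol ether, PMB ether on i, TBS arms) | CC(C)(C)[Si]1(C(C)(C)C)OC[C@]2(C)[C@@H]3[C@@H](CO[Si](C)(C)C(C)(C)C)[C@@](C(=O)n4nc(C)cc4C)([C@H]3[C@H](C)O[Si](C)(C)C(C)(C)C)[C@H](OCc4ccc(OC)cc4)C=C2O1 | intermediate
22 | primary alcohol (CH2OH on h) | CC(C)(C)[Si]1(C(C)(C)C)OC[C@]2(C)[C@@H]3[C@@H](CO[Si](C)(C)C(C)(C)C)[C@@](CO)([C@H]3[C@H](C)O[Si](C)(C)C(C)(C)C)[C@H](OCc4ccc(OC)cc4)C=C2O1 | intermediate
23 | mesylate of 22 | CC(C)(C)[Si]1(C(C)(C)C)OC[C@]2(C)[C@@H]3[C@@H](CO[Si](C)(C)C(C)(C)C)[C@@](COS(C)(=O)=O)([C@H]3[C@H](C)O[Si](C)(C)C(C)(C)C)[C@H](OCc4ccc(OC)cc4)C=C2O1 | intermediate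
24 | methyl compound (CH3 on h) | CC(C)(C)[Si]1(C(C)(C)C)OC[C@]2(C)[C@@H]3[C@@H](CO[Si](C)(C)C(C)(C)C)[C@@](C)([C@H]3[C@H](C)O[Si](C)(C)C(C)(C)C)[C@H](OCc4ccc(OC)cc4)C=C2O1 | intermediate
25 | keto triol | OC[C@]1(C)[C@@H]2[C@@H](CO)[C@@](C)([C@H]2[C@H](C)O)[C@H](OCc3ccc(OC)cc3)CC1=O | intermediate
26 | tetraol | OC[C@]1(C)[C@@H]2[C@@H](CO)[C@@](C)([C@H]2[C@H](C)O)[C@H](OCc3ccc(OC)cc3)C[C@H]1O | intermediate
27 | acetonide diol | CC1(C)OC[C@]2(C)[C@@H]3[C@@H](CO)[C@@](C)([C@H]3[C@H](C)O)[C@H](OCc4ccc(OC)cc4)C[C@H]2O1 | intermediate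
28 | keto aldehyde | CC1(C)OC[C@]2(C)[C@@H]3[C@@H](C=O)[C@@](C)([C@H]3C(C)=O)[C@H](OCc4ccc(OC)cc4)C[C@H]2O1 | intermediate
29 | β-ketophosphonate | CC1(C)OC[C@]2(C)[C@@H]3[C@@H](C(=O)CP(=O)(OC)OC)[C@@](C)([C@H]3C(C)=O)[C@H](OCc4ccc(OC)cc4)C[C@H]2O1 | intermediate
30 | tricyclic enone acetonide | CC1(C)OC[C@]2(C)[C@@H]3[C@H]4C(=O)C=C(C)[C@@H]3[C@@]4(C)[C@H](OCc5ccc(OC)cc5)C[C@H]2O1 | intermediate
31 | enone diol | OC[C@]1(C)[C@@H]2[C@H]3C(=O)C=C(C)[C@@H]2[C@@]3(C)[C@H](OCc4ccc(OC)cc4)C[C@H]1O | intermediate
32 | mono-angelate | C/C=C(/C)C(=O)OC[C@]1(C)[C@@H]2[C@H]3C(=O)C=C(C)[C@@H]2[C@@]3(C)[C@H](OCc4ccc(OC)cc4)C[C@H]1O | intermediate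
33 | angelate acetate | C/C=C(/C)C(=O)OC[C@]1(C)[C@@H]2[C@H]3C(=O)C=C(C)[C@@H]2[C@@]3(C)[C@H](OCc4ccc(OC)cc4)C[C@H]1OC(C)=O | intermediate
34 | alcohol with free OH on i | C/C=C(/C)C(=O)OC[C@]1(C)[C@@H]2[C@H]3C(=O)C=C(C)[C@@H]2[C@@]3(C)[C@H](O)C[C@H]1OC(C)=O | intermediate
35 | CNP0179010.1 | C/C=C(/C)C(=O)OC[C@]1(C)[C@@H]2[C@H]3C(=O)C=C(C)[C@@H]2[C@@]3(C)[C@H](OC(=O)C=C(C)C)C[C@H]1OC(C)=O | target

**Step count**
Total: 26 steps. Longest linear sequence: 23 steps (steps 1–8, then 12–26); the diene branch (steps 9–11) joins at step 12.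

**Steps most likely to fail**

Step 12 (proposed new method). The fully substituted carbon a may fail to reach b, so that the Lewis acid instead isomerises the bicyclobutane or degrades the dienol ether; if the addition occurs, the side of approach may not be controlled by the ligand. The fallback lowers the substitution of the nucleophilic terminus to the level for which this annulation type is established and builds the quaternary centre afterwards by known enolate chemistry. It sets out from 15 and 18. Ketone 18 is silylated (TMSOTf, Et3N) to (1E,3Z)-1-[(4-methoxybenzyl)oxy]-3-(trimethylsilyloxy)penta-1,3-diene F1. Annulation of F1 with 15 under the conditions of step 12 gives the a-H silyl enol ether adduct F2, which mild acid converts to the a-H ketone F3. Thermodynamic enol silylation (TMSOTf, Et3N) gives the a=k trimethylsilyl enol ether F4. Mukaiyama aldol reaction with aqueous formaldehyde (Yb(OTf)3, THF) gives the hydroxymethyl ketone F5; the face of this aldol step, and hence the configuration at a, would have to be established. Treatment of F5 with t-Bu2Si(OTf)2 and Et3N returns to the route at 21.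

Step 6. The tertiary C3–H of the rhodium carbene may migrate (1,2-hydride shift to a dienoate), or the ring may close with the silyloxymethyl group endo. The fallback replaces the carbene by two enolate alkylations and sets out from 10. Shi epoxidation (fructose-derived ketone of the enantiomer that delivers oxygen to the face opposite the later C2 bonds, KHSO5, K2CO3, MeCN/buffer) gives the trans-epoxy ester F6. LiN(SiMe3)2 induces 3-exo-tet opening at C4 with inversion to the cyclopropyl carbinol F7. Mesylation gives the mesylate F8, and a second enolate alkylation (LiN(SiMe3)2 or KOt-Bu, 3-exo-tet with inversion at C5) closes the second cyclopropane. Both C–O bonds are replaced on the face opposite oxygen, so the net result is the syn addition of C2 that the carbene would have given, and the route is rejoined at 13.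

Step 15. Hydride substitution at the neopentyl-type carbon may be slow, leaving room for S–O cleavage back to 22 or for cyclic ether formation by attack of a neighbouring arm oxygen on the mesylate. The fallback changes from polar substitution to C–O homolysis and sets out from 22. 1,1′-Thiocarbonyldiimidazole gives the O-alkyl imidazole-1-carbothioate F9. Barton–McCombie deoxygenation with Bu3SnH at high concentration (AIBN, toluene, 80–110 °C) is meant to trap the cyclobutylcarbinyl radical faster than it can open, and returns to the route at 24.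

**Further compounds**
F1 | step 12 | (1E,3Z)-1-[(4-methoxybenzyl)oxy]-3-(trimethylsilyloxy)penta-1,3-diene | C/C=C(O[Si](C)(C)C)/C=C/OCc1ccc(OC)cc1
F2 | step 12 | a-H silyl enol ether adduct | C[C@@H]1[C@@H]2[C@@H](CO[Si](C)(C)C(C)(C)C)[C@@](C(=O)n3nc(C)cc3C)([C@H]2[C@H](C)O[Si](C)(C)C(C)(C)C)[C@H](OCc3ccc(OC)cc3)C=C1O[Si](C)(C)C
F3 | step 12 | a-H ketone | C[C@@H]1[C@@H]2[C@@H](CO[Si](C)(C)C(C)(C)C)[C@@](C(=O)n3nc(C)cc3C)([C@H]2[C@H](C)O[Si](C)(C)C(C)(C)C)[C@H](OCc3ccc(OC)cc3)CC1=O
F4 | step 12 | a=k trimethylsilyl enol ether | CC=1[C@@H]2[C@@H](CO[Si](C)(C)C(C)(C)C)[C@@](C(=O)n3nc(C)cc3C)([C@H]2[C@H](C)O[Si](C)(C)C(C)(C)C)[C@H](OCc3ccc(OC)cc3)CC=1O[Si](C)(C)C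
F5 | step 12 | hydroxymethyl ketone | OC[C@]1(C)[C@@H]2[C@@H](CO[Si](C)(C)C(C)(C)C)[C@@](C(=O)n3nc(C)cc3C)([C@H]2[C@H](C)O[Si](C)(C)C(C)(C)C)[C@H](OCc3ccc(OC)cc3)CC1=O
F6 | step 6 | trans-epoxy ester | COC(=O)C[C@H](CO[Si](C)(C)C(C)(C)C)[C@H]1O[C@@H]1[C@H](C)O[Si](C)(C)C(C)(C)C
F7 | step 6 | cyclopropyl carbinol (C2 of the ester unassigned) | COC(=O)C1[C@H](CO[Si](C)(C)C(C)(C)C)[C@H]1[C@H](O)[C@H](C)O[Si](C)(C)C(C)(C)C
F8 | step 6 | mesylate of F7 | COC(=O)C1[C@H](CO[Si](C)(C)C(C)(C)C)[C@H]1[C@H](OS(C)(=O)=O)[C@H](C)O[Si](C)(C)C(C)(C)C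
F9 | step 15 | O-alkyl imidazole-1-carbothioate of 22 | CC(C)(C)[Si]1(C(C)(C)C)OC[C@]2(C)[C@@H]3[C@@H](CO[Si](C)(C)C(C)(C)C)[C@@](COC(=S)n4ccnc4)([C@H]3[C@H](C)O[Si](C)(C)C(C)(C)C)[C@H](OCc4ccc(OC)cc4)C=C2O1
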